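Of the 3 questions, two ask an amount of target and the remaining one follows from those, so we need one number: how fast target appears at the temperature of both flasks.

| flask | starting material | second substrate | free enzyme | added ligand | temperature | remark | time |
|---|---|---|---|---|---|---|---|
| zeta | 0.050 M | 0.025 M | 25 µM | 15 µM | 25 °C | run made earlier |  |
| eta | 0.050 M | 0.025 M | 25 µM | 27 µM | 36 °C | run made earlier |  |
| Sunday's | 0.050 M | 0.0250 M | 25 µM | 12 µM | 30 °C |  | 3.0 min |
| Thursday's | 0.050 M | 0.0250 M | 25 µM | 18 µM | 30 °C |  | 5.0 min |

| zeta: time / min | zeta: target / % | eta: time / min | eta: target / % |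
|---|---|---|---|
| 0.667 | 8.7 | 0.250 | 11.9 |
| 1.33 | 17.0 | 0.667 | 28.5 |
| 2.00 | 28.2 | 1.33 | 48.7 |
| 2.50 | 33.6 | 2.00 | 64.2 |
| 3.00 | 37.1 | 2.50 | 75.0 |
| 4.00 | 47.5 | 4.00 | 85.9 |

(each reading ± 1 percentage point)

- the winner by amount of target, in percent of the starting material charged; "neither" if no more than 2 percentage points parts them (Sunday's / Thursday's / neither)
- how much target is there at the end, in percent of the starting material charged: Sunday's
- how much target is there at the end, in percent of the starting material charged: Thursday's



Let x be the fraction of the charged starting material read as target, and define the rate constant k as ln(1/(1−x))/t. Its inverse, 1/k, we call the lifetime. We read the runs as a ladder of times. On the first rung, whatever enzyme, ligand and substrates do among themselves shows no lag in the eta run: its first reading, at 0.250 min, gives 0.507 min⁻¹, and the reading at 1.33 min gives 0.502 min⁻¹. The second rung is the making of target, with a lifetime of 1.99 min in the eta run. In the zeta run, k is 0.161 min⁻¹ and the lifetime is 6.21 min. On the third rung, any slowing stays out of sight: the eta reading at 4.00 min still gives 0.490 min⁻¹. That reading also stands for 0.0430 M of target, more than the 0.025 M of second substrate, so target is not tied to second substrate one for one.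

The two runs change ligand and temperature together. Our own reckoning assumes that the ligand hardly matters, puts the whole change of k on temperature, and takes ln k straight across. This gives the carried quantity, the rate constant at the flasks' temperature with 25 µM of free enzyme, 0.270 min⁻¹. We also assume that k follows the enzyme charge. Then we reckon 55.5% for Sunday's and 74.1% for Thursday's.

The forecast names Thursday's, with 40% (32% to 47%) for Sunday's and 72% (62% to 81%) for Thursday's, reading that “the ligand is a tight activator, one per enzyme”. Our figure for Sunday's lies above that range.

The flasks give 60.7% for Sunday's and 77.4% for Thursday's, so the winner is Thursday's.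

    second substrate + free enzyme ⇌ complex B (K = 300 M⁻¹, k = 2400 M⁻¹ s⁻¹, Ea = 36.0 kJ mol⁻¹, ΔH = −74.0 kJ mol⁻¹)
    free enzyme + added ligand ⇌ idle complex, settled at all times (K = 1.30 × 10⁵ M⁻¹, ΔH = −11.0 kJ mol⁻¹)
    complex B → free enzyme + second product (k = 1.20 s⁻¹, Ea = 64.0 kJ mol⁻¹)
    complex A → free enzyme + target (k = 18.0 s⁻¹, Ea = 63.0 kJ mol⁻¹)
    free enzyme → unfolded enzyme (k = 1.60 × 10⁻⁴ s⁻¹, Ea = 237 kJ mol⁻¹)
    starting material + target → side product (k = 0.0200 M⁻¹ s⁻¹, Ea = 49.0 kJ mol⁻¹)
    starting material + free enzyme ⇌ complex A (K = 250 M⁻¹, k = 12000 M⁻¹ s⁻¹, Ea = 9.00 kJ mol⁻¹, ΔH = 4.00 kJ mol⁻¹)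
    (constants at 30 °C)

The scheme holds a step that our reckoning never used: second substrate takes free enzyme into complex B, which stands at 58.1% of the catalyst charged at the end of Thursday's flask. Thursday's flask reaches 77.4% mainly because complex B can fall back to second substrate and free enzyme. The same run without that falling back stands at 32.8%.

A neighbour of Sunday's, charged with 15.0 µM of free enzyme, has k scaled to 0.162 min⁻¹, which gives 38.5% of target. The computed flask gives 40.0%.

(All runs are calculated on assumed constants; scatter was added.)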